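## Retrosynthetic overview

1. Target 8 ⇒ 6, (R)-δ-tocotrienol: the C-5 formyl group is removed; it is put on last by phenoxide-directed ortho-formylation (C-5 is the more reactive ortho position of a 6-chromanol).
2. 6 ⇒ 5: the dihydropyran ring is opened at O1–C2. Forward, the open-chain geranylgeranyl quinol is closed by enantioselective proton-initiated cyclisation onto its proximal alkene, as tocopherol cyclase does; this sets C-2 (R), the only stereocentre.
3. 5 ⇒ 3: para-hydroxylation of a 2,6-disubstituted phenol (through quinone 4). This fixes the quinol substitution pattern, which direct prenylation of methylhydroquinone would not give (it alkylates mainly para to the methyl group).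
4. 3 ⇒ 1 + 2: ortho C-geranylgeranylation of o-cresol with all-E-geranylgeraniol.
5. Ring order: the benzene ring is bought with 1; the pyran ring is the only ring formed (step 3).

Abbreviation: geranylgeranyl = (2E,6E,10E)-3,7,11,15-tetramethylhexadeca-2,6,10,14-tetraen-1-yl.

Assumption: all-E-geranylgeraniol 2 is taken as purchasable, and the chiral acid of step 3 (a catalyst, made separately from BINOL) is not counted as a step. Whichever enantiomer of the acid delivers the 2R chromanol (comparison with authentic (R)-δ-tocotrienol) is the one used.

## Route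

**Step 1**
Reactants: 1 2-methylphenol (o-cresol); 2 (2E,6E,10E)-geranylgeraniol
Product: 3 2-geranylgeranyl-6-methylphenol
Conditions: acidic Al2O3 (about 2 g per mmol of 2), 1 (3 equiv), ClCH2CH2Cl, reflux, 24 h
Reagents that add atoms: none
Why: Alumina-templated ortho-selective Friedel–Crafts allylation, in which phenol and allylic alcohol are both bound to the acidic Al2O3 surface so that the allyl cation is delivered through its primary carbon to the only free ortho carbon with the 2E geometry kept (as known for geraniol and farnesol); no stereocentre is formed.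

**Step 2**
Reactants: 3 2-geranylgeranyl-6-methylphenol
Product: 5 2-geranylgeranyl-6-methylbenzene-1,4-diol, via 2-geranylgeranyl-6-methylbenzoquinone 4 (not isolated)
Conditions: (KSO3)2NO (2.5 equiv), KH2PO4, acetone/H2O, 0 °C to rt; then aq. Na2S2O4 (3 equiv), rt, Ar
Reagents that add atoms: potassium nitrosodisulfonate (Fremy's salt), [K+].[K+].[O-]S(=O)(=O)N([O])S(=O)(=O)[O-]
Why: Teuber oxidation, in which the phenoxyl radical is trapped at its free para carbon by a second nitrosodisulfonate radical to give para-quinone 4, which dithionite reduces in the same flask to the quinol; the isolated trisubstituted alkenes react with neither reagent, and no stereocentre is involved.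

**Step 3**
Reactants: 5 2-geranylgeranyl-6-methylbenzene-1,4-diol
Product: 6 (R)-δ-tocotrienol
Conditions: IDPi acid (5 mol%, using the enantiomer that gives the 2R chromanol), methylcyclohexane, 40 °C, Ar, 48 h. The acid is the imidodiphosphorimidate HN[P(=NSO2CF3)(O,O′-binaphthyldiyl)]2 built from two 3,3′-bis[3,5-bis(trifluoromethyl)phenyl]-1,1′-bi-2-naphthol units of the same hand.
Reagents that add atoms: none
Why: Proposed new method: an enantioselective Brønsted acid-catalysed intramolecular hydroalkoxylation that imitates tocopherol cyclase, in which the confined acid delivers its proton to C-2′ of the proximal E-alkene while the hydrogen-bonded C-1 phenol oxygen closes onto the Re face of the developing tertiary cation at C-3′ in one asynchronous concerted event (six-membered ring, Markovnikov), which sets C-2 as R, and the three distal alkenes, having no internal nucleophile to assist protonation, should stay untouched in a hydrocarbon solvent; the closest known reaction types are the IDPi-catalysed asymmetric hydroalkoxylation of unactivated alkenols to tertiary cyclic ethers and IDPi-catalysed enantioselective polyene cyclisation.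

**Step 4**
Reactants: 6 (R)-δ-tocotrienol
Product: 8 (R)-5-formyl-δ-tocotrienol, via 5-hydroxymethyl-δ-tocotrienol 7 (not isolated)
Conditions: MgCl2 (2 equiv), Et3N (4 equiv), (CH2O)n (6 equiv), THF, reflux, 4 h; then 1 M HCl, 0 °C
Reagents that add atoms: paraformaldehyde (reacts as formaldehyde), C=O
Why: Casnati–Skattebøl ortho-formylation, in which the magnesium phenoxide delivers formaldehyde to an ortho carbon and a second formaldehyde oxidises the benzylic alkoxide 7 to the aldehyde by hydride transfer, with C-5 expected to be favoured over C-7 (a few to one, minor isomer removed by chromatography) because the annulated ring fixes more double-bond character in the C5–C6 bond, and the quaternary C-2 ether centre and the alkenes are inert to these basic conditions.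

## Compound list

1 | 2-methylphenol (o-cresol) | Cc1ccccc1O | starting material
2 | (2E,6E,10E)-3,7,11,15-tetramethylhexadeca-2,6,10,14-tetraen-1-ol (all-E-geranylgeraniol) | CC(C)=CCC/C(C)=C/CC/C(C)=C/CC/C(C)=C/CO | starting material
3 | 2-methyl-6-[(2E,6E,10E)-3,7,11,15-tetramethylhexadeca-2,6,10,14-tetraen-1-yl]phenol | CC(C)=CCC/C(C)=C/CC/C(C)=C/CC/C(C)=C/Cc1cccc(C)c1O | intermediate
4 | 2-methyl-6-[(2E,6E,10E)-3,7,11,15-tetramethylhexadeca-2,6,10,14-tetraen-1-yl]cyclohexa-2,5-diene-1,4-dione (not isolated) | CC(C)=CCC/C(C)=C/CC/C(C)=C/CC/C(C)=C/CC1=CC(=O)C=C(C)C1=O | intermediate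
5 | 2-methyl-6-[(2E,6E,10E)-3,7,11,15-tetramethylhexadeca-2,6,10,14-tetraen-1-yl]benzene-1,4-diol | CC(C)=CCC/C(C)=C/CC/C(C)=C/CC/C(C)=C/Cc1cc(O)cc(C)c1O | intermediate
6 | (2R)-2,8-dimethyl-2-[(3E,7E)-4,8,12-trimethyltrideca-3,7,11-trien-1-yl]-3,4-dihydro-2H-chromen-6-ol, (R)-δ-tocotrienol | CC(C)=CCC/C(C)=C/CC/C(C)=C/CC[C@]1(C)CCc2cc(O)cc(C)c2O1 | intermediate
7 | (2R)-5-(hydroxymethyl)-2,8-dimethyl-2-[(3E,7E)-4,8,12-trimethyltrideca-3,7,11-trien-1-yl]-3,4-dihydro-2H-chromen-6-ol (not isolated; present as its magnesium salt, drawn neutral) | CC(C)=CCC/C(C)=C/CC/C(C)=C/CC[C@]1(C)CCc2c(CO)c(O)cc(C)c2O1 | intermediate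
8 | (2R)-6-hydroxy-2,8-dimethyl-2-[(3E,7E)-4,8,12-trimethyltrideca-3,7,11-trien-1-yl]-3,4-dihydro-2H-chromene-5-carbaldehyde | CC(C)=CCC/C(C)=C/CC/C(C)=C/CC[C@]1(C)CCc2c(C=O)c(O)cc(C)c2O1 | target

## Step count and risks

Total steps: 4. Longest linear sequence: 4 steps (1 or 2 → 3 → 5 → 6 → 8).

**Step 3 (highest risk).** The risks are site selectivity among four trisubstituted alkenes and the level of enantio-induction. Fallback: replace the small-molecule acid by the enzyme. Compound 5 is a native substrate of plant tocopherol cyclase. It is solubilised with detergent and incubated with a cell-free preparation of recombinant Arabidopsis thaliana tocopherol cyclase (VTE1, expressed in Escherichia coli) in degassed phosphate buffer, pH 7, 30 °C, under argon. The enzyme closes only the proximal alkene and gives the natural 2R chromanol. The fallback sets out from 5 and returns to the route at 6; it makes no compound outside the list (F0).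

**Step 1.** The risks are cationic cyclisation of the polyene on hot acidic alumina and para- or bis-alkylation. Fallback: change from surface-templated Friedel–Crafts chemistry to SN2 C-alkylation of a phenoxide ion pair. Alcohol 2 is converted with PBr3 in Et2O at −10 °C into (2E,6E,10E)-geranylgeranyl bromide F1. Phenol 1 is deprotonated with NaH in toluene to sodium 2-methylphenolate F2. As a tight ion pair in the non-polar solvent, the phenolate is alkylated by the bromide at its free ortho carbon (rt) without any carbocation, giving 3; the O-allyl ether by-product is removed by chromatography. The fallback sets out from 1 and 2 and returns at 3.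

**Step 4.** The risks are an insufficient C-5 to C-7 ratio and bis-formylation. Fallback: deliver the one-carbon unit by a [2,3]-sigmatropic shift instead of electrophilic attack (Gassman ortho-formylation).
- Chromanol 6 is added at −70 °C in CH2Cl2 to 1,3-dithiane that has been activated with N-chlorosuccinimide. This gives the aryloxysulfonium salt 1-{[(2R)-2,8-dimethyl-2-(4,8,12-trimethyltrideca-3,7,11-trienyl)chroman-6-yl]oxy}-1,3-dithian-1-ium chloride F3, which is not isolated.
- Et3N forms the sulfur ylide, which shifts to the ortho carbon joined to oxygen by the bond of higher double-bond character (C-5, as in Claisen rearrangements of such ring-fused phenols). Rearomatisation gives (2R)-5-(1,3-dithian-2-yl)-δ-tocotrienol F4, which is purified.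
- Alkylative hydrolysis of the dithiane (MeI, CaCO3, MeCN/H2O, 40 °C) gives the aldehyde.

The fallback sets out from 6 and returns at 8.

## Further compounds

F0 | step 3 | none | none
F1 | step 1 | (2E,6E,10E)-1-bromo-3,7,11,15-tetramethylhexadeca-2,6,10,14-tetraene (geranylgeranyl bromide) | CC(C)=CCC/C(C)=C/CC/C(C)=C/CC/C(C)=C/CBr
F2 | step 1 | sodium 2-methylphenolate | Cc1ccccc1[O-].[Na+]
F3 | step 4 | 1-{[(2R)-2,8-dimethyl-2-[(3E,7E)-4,8,12-trimethyltrideca-3,7,11-trien-1-yl]-3,4-dihydro-2H-chromen-6-yl]oxy}-1,3-dithian-1-ium chloride | CC(C)=CCC/C(C)=C/CC/C(C)=C/CC[C@]1(C)CCc2cc(O[S+]3CCCSC3)cc(C)c2O1.[Cl-]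
F4 | step 4 | (2R)-5-(1,3-dithian-2-yl)-2,8-dimethyl-2-[(3E,7E)-4,8,12-trimethyltrideca-3,7,11-trien-1-yl]-3,4-dihydro-2H-chromen-6-ol | CC(C)=CCC/C(C)=C/CC/C(C)=C/CC[C@]1(C)CCc2c(C3SCCCS3)c(O)cc(C)c2O1
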